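The oxirane C1–C10 bond of the germacrane frame lies between two CH2–CH(O) units (C2–C3 and C9–C8), so the ten-membered carbocycle is cut there into an allyl carbinol at C3 and a methallyl carbinol at C8, each set by reagent-controlled allylboration. Ring-closing metathesis of this seco-diene, pre-folded by the cis C4=C5 olefin and the trans γ-lactone on C6/C7 (from a chiral butenolide), closes the ring and forms C1=C10 in one operation. The Z-cyclodecene expected for a medium ring is then converted into the trans-epoxide by syn-dihydroxylation and invertive cyclodehydration; the exocyclic methylene and the enolisable ester are introduced only after ring closure.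

Key step: step 14

Assumption: (R)-2-methylbutanoic acid, methyl angelate and (5S)-5-(hydroxymethyl)furan-2(5H)-one are purchased; ring atoms carry germacrane numbers (C1–C15); the ring closure is taken to give the Z olefin, as is usual for medium rings, and the E case is covered by a fallback.

Step 1
Reactants: 1 methyl angelate [methyl (2Z)-2-methylbut-2-enoate]
Product: 2 (2Z)-2-methylbut-2-en-1-ol
Conditions: iBu2AlH (2.2 equiv), CH2Cl2, −78 → 0 °C; Rochelle-salt work-up
Reagents that add atoms: none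
Why: 1,2-Hydride reduction of the conjugated ester at low temperature leaves the Z-trisubstituted olefin unreduced and unisomerised (ester reduction).

Step 2
Reactants: 2 (2Z)-2-methylbut-2-en-1-ol
Product: 3 [(2R,3S)-2,3-dimethyloxiran-2-yl]methanol
Conditions: Ti(OiPr)4 (10 mol %), D-(−)-diethyl tartrate (12 mol %), t-BuOOH, 4 Å molecular sieves, CH2Cl2, −20 °C
Reagents that add atoms: tert-butyl hydroperoxide, CC(C)(C)OO
Why: Sharpless asymmetric epoxidation of the Z-allylic alcohol, in which the D-(−)-tartrate complex should deliver oxygen to the face that gives the (2R,3S)-epoxy alcohol, the syn addition keeping C1 and C4 cis.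

Step 3
Reactants: 3 [(2R,3S)-2,3-dimethyloxiran-2-yl]methanol
Product: 5 (2S,3S)-2,3-dimethyloxirane-2-carboxylic acid, via epoxy aldehyde 4 (not isolated)
Conditions: RuCl3·xH2O (2 mol %), NaIO4, MeCN/EtOAc/H2O, 0 °C → rt
Reagents that add atoms: water, O
Why: RuO4 formed from RuCl3 and NaIO4 oxidises the primary alcohol through the aldehyde hydrate to the acid, and the epoxide stereocentres (no α-hydrogen at C2) are not touched.

Step 4
Reactants: 6 (5S)-5-(hydroxymethyl)furan-2(5H)-one
Product: 7 (5S)-5-{[(tert-butyldiphenylsilyl)oxy]methyl}furan-2(5H)-one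
Conditions: TBDPSCl, imidazole, DMF, 0 °C → rt
Reagents that add atoms: tert-butyl(chloro)diphenylsilane, CC(C)(C)[Si](Cl)(c1ccccc1)c1ccccc1
Why: Silylation of the primary alcohol gives an acid-stable ether (needed in step 6) whose bulk shields one face of the butenolide.

Step 5
Reactants: 7 (5S)-5-{[(tert-butyldiphenylsilyl)oxy]methyl}furan-2(5H)-one
Product: 8 (4S,5S)-5-{[(tert-butyldiphenylsilyl)oxy]methyl}-4-(1,3-dioxolan-2-yl)oxolan-2-one
Conditions: 1,3-dioxolane (solvent), Ph2CO (10 mol %), hν (medium-pressure Hg lamp, Pyrex), rt, degassed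
Reagents that add atoms: 1,3-dioxolane, C1COCO1
Why: The benzophenone-generated, nucleophilic 1,3-dioxolan-2-yl radical adds to the β-carbon of the butenolide anti to the C5 silyloxymethyl group (radical conjugate addition), which sets the trans C7 stereocentre and brings in C8 as a masked aldehyde.

Step 6
Reactants: 8 (4S,5S)-5-{[(tert-butyldiphenylsilyl)oxy]methyl}-4-(1,3-dioxolan-2-yl)oxolan-2-one
Product: 9 (2S,3S)-2-{[(tert-butyldiphenylsilyl)oxy]methyl}-5-oxooxolane-3-carbaldehyde
Conditions: 1 M HCl, THF, rt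
Reagents that add atoms: water, O
Why: Acid-catalysed acetal hydrolysis frees the C8 aldehyde while the TBDPS ether and the lactone survive, and the trans arrangement at C7 is the thermodynamically preferred one, so enolisation cannot erode it.

Step 7
Reactants: 9 (2S,3S)-2-{[(tert-butyldiphenylsilyl)oxy]methyl}-5-oxooxolane-3-carbaldehyde
Product: 11 (4R,5S)-5-{[(tert-butyldiphenylsilyl)oxy]methyl}-4-[(1R)-1-hydroxy-3-methylbut-3-en-1-yl]oxolan-2-one, via borinate ester 10 (not isolated)
Conditions: (+)-Ipc2B(2-methylallyl) [made in the flask from (+)-Ipc2BOMe (from (−)-α-pinene) and 2-methylallylmagnesium chloride], Et2O, −78 °C; then pH 7 buffer, H2O2, MeOH, 0 °C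
Reagents that add atoms: 2-methylallylmagnesium chloride, CC(=C)C[Mg]Cl
Why: Brown methallylboration through a chair Zimmerman–Traxler transition state, in which the isopinocampheyl groups from (−)-α-pinene direct addition to the Re face of the aldehyde and set (8R) under reagent control.

Step 8
Reactants: 11 (4R,5S)-5-{[(tert-butyldiphenylsilyl)oxy]methyl}-4-[(1R)-1-hydroxy-3-methylbut-3-en-1-yl]oxolan-2-one; 5 (2S,3S)-2,3-dimethyloxirane-2-carboxylic acid
Product: 13 (1R)-1-[(2S,3R)-2-{[(tert-butyldiphenylsilyl)oxy]methyl}-5-oxooxolan-3-yl]-3-methylbut-3-en-1-yl (2S,3S)-2,3-dimethyloxirane-2-carboxylate, via mixed anhydride 12 (not isolated)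
Conditions: 2,4,6-trichlorobenzoyl chloride, Et3N, THF, rt; then 11, DMAP, toluene, rt
Reagents that add atoms: none
Why: Yamaguchi esterification acylates the hindered secondary alcohol with the α-quaternary, non-epimerisable epoxy acid and leaves all stereocentres alone.

Step 9
Reactants: 13 (silyl ether from step 8)
Product: 14 (1R)-1-[(2S,3R)-2-(hydroxymethyl)-5-oxooxolan-3-yl]-3-methylbut-3-en-1-yl (2S,3S)-2,3-dimethyloxirane-2-carboxylate
Conditions: HF·pyridine, pyridine/THF, 0 °C → rt
Reagents that add atoms: none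
Why: Fluoride cleaves the primary silyl ether under buffered conditions that the electron-poor glycidic ester, the lactone and the 1,1-disubstituted olefin should tolerate.

Step 10
Reactants: 14 (primary alcohol from step 9)
Product: 15 (1R)-1-[(2S,3R)-2-formyl-5-oxooxolan-3-yl]-3-methylbut-3-en-1-yl (2S,3S)-2,3-dimethyloxirane-2-carboxylate
Conditions: Dess–Martin periodinane, NaHCO3, CH2Cl2, 0 °C → rt
Reagents that add atoms: none
Why: Dess–Martin oxidation gives the aldehyde under neutral buffered conditions, which avoids epimerisation of the α-oxygenated C6 centre.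

Step 11
Reactants: 15 (aldehyde from step 10)
Product: 16 (1R)-1-{(2S,3R)-2-[(1Z)-2-iodoprop-1-en-1-yl]-5-oxooxolan-3-yl}-3-methylbut-3-en-1-yl (2S,3S)-2,3-dimethyloxirane-2-carboxylate
Conditions: (1-iodoethyl)triphenylphosphonium iodide, NaN(SiMe3)2, THF, −78 °C; then 15, −78 → −20 °C
Reagents that add atoms: (1-iodoethyl)triphenylphosphonium iodide, CC(I)[P+](c1ccccc1)(c1ccccc1)c1ccccc1.[I-]
Why: Stork–Zhao-type Wittig olefination with the α-iodo ylide is kinetically Z-selective, placing iodine cis to C6 and so fixing the geometry of the later C4=C5 olefin.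

Step 12
Reactants: 16 (Z-alkenyl iodide from step 11)
Product: 17 (1R)-3-methyl-1-{(2R,3R)-2-[(1Z)-2-methyl-3-oxoprop-1-en-1-yl]-5-oxooxolan-3-yl}but-3-en-1-yl (2S,3S)-2,3-dimethyloxirane-2-carboxylate
Conditions: Pd(PPh3)4 (5 mol %), CO (1 atm), Bu3SnH (slow addition), THF, 50 °C
Reagents that add atoms: carbon monoxide, [C-]#[O+]
Why: Palladium-catalysed reductive carbonylation (oxidative addition with retention, CO insertion, hydride transfer from tin, reductive elimination) converts the alkenyl iodide into the enal without changing the olefin geometry.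

Step 13
Reactants: 17 (Z-enal from step 12)
Product: 19 (1R)-1-{(2R,3R)-2-[(1Z,3S)-3-hydroxy-2-methylhexa-1,5-dien-1-yl]-5-oxooxolan-3-yl}-3-methylbut-3-en-1-yl (2S,3S)-2,3-dimethyloxirane-2-carboxylate, via borinate ester 18 (not isolated)
Conditions: (−)-Ipc2B(allyl) (from (+)-α-pinene), Et2O, −78 °C; then pH 7 buffer, H2O2, MeOH, 0 °C
Reagents that add atoms: (−)-B-allyldiisopinocampheylborane, C=CCB([C@@H]1C[C@@H]2C[C@H]([C@H]1C)C2(C)C)[C@@H]1C[C@@H]2C[C@H]([C@H]1C)C2(C)C
Why: Brown allylboration, in which the reagent from (+)-α-pinene adds to the Si face of the Z-enal through a chair transition state and sets (3S), while lactone and ester do not react at −78 °C.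

Step 14
Reactants: 19 (seco-diene from step 13)
Product: 20 (1(10)Z,4Z,3S,6R,7R,8R)-3-hydroxy-13-norgermacra-1(10),4-dien-12,6-olid-8-yl (2S,3S)-2,3-dimethyloxirane-2-carboxylate
Conditions: second-generation Grubbs catalyst RuCl2(=CHPh)(PCy3)(H2IMes) (10–15 mol %, added in portions), 1,4-benzoquinone (10 mol %), toluene (1 mM), 80 → 110 °C, argon sparge
Reagents that add atoms: none
Why: The ruthenium benzylidene loads onto the monosubstituted C1 vinyl group, and the new alkylidene closes onto the 1,1-disubstituted C10 olefin through a ruthenacyclobutane whose cycloreversion releases ethylene and forms C1=C10 (ring-closing olefin metathesis; the closest known cases are closures of ten-membered rings and of trisubstituted cycloalkenes with N-heterocyclic-carbene ruthenium catalysts). The ten-membered carbocycle C1–C10 is closed by this [2+2]/retro-[2+2] sequence, driven by loss of ethylene. No sp3 stereocentre is formed; the new stereoelement is the C1=C10 geometry, expected to be Z because the cis,cis-cyclodeca-1,5-diene is the less strained isomer and is reached through the less strained metallacycle. The step needs ring closure to outrun oligomerisation and the catalyst to ignore the other olefins: high dilution and portionwise catalyst addition serve the first, and the cis C4=C5 olefin and the trans-fused C6/C7 lactone act as turn elements that hold C1 and C10 close. The trisubstituted C4=C5 bond, flanked by two allylic C–O bonds, should be inert, and the exocyclic methylene is deliberately still absent so that an eight-membered closure onto C13 cannot compete.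

Step 15
Reactants: 20 (ring-closed hydroxy lactone from step 14)
Product: 23 (1(10)Z,4Z,3S,6R,7R,8R)-3-hydroxygermacra-1(10),4,11(13)-trien-12,6-olid-8-yl (2S,3S)-2,3-dimethyloxirane-2-carboxylate, via Mannich base 21 (not isolated), via ammonium iodide 22 (not isolated)
Conditions: LiN(iPr)2 (2.2 equiv), THF, −78 °C; CH2=NMe2+ I−, −78 °C → rt; then MeI, MeOH, rt; then aq. NaHCO3, EtOAc
Reagents that add atoms: N,N-dimethylmethyleneiminium iodide (Eschenmoser's salt), C=[N+](C)C.[I-]
Why: The dianion (C3 alkoxide plus lactone enolate; the only ester present has no α-hydrogen) is aminomethylated at C11 (Mannich reaction), and quaternisation followed by mild-base elimination gives the exocyclic methylene C13.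

Step 16
Reactants: 23 (α-methylene lactone from step 15); 24 (R)-2-methylbutanoic acid
Product: 25 (1(10)Z,4Z,3S,6R,7R,8R)-3-[(2R)-2-methylbutanoyloxy]germacra-1(10),4,11(13)-trien-12,6-olid-8-yl (2S,3S)-2,3-dimethyloxirane-2-carboxylate
Conditions: DCC, DMAP (cat.), CH2Cl2, 0 °C
Reagents that add atoms: none
Why: Steglich esterification of the allylic C3 alcohol under mild carbodiimide conditions should neither epimerise the α-stereocentre of the acid nor touch the α-methylene lactone, and no strong base follows this step.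

Step 17
Reactants: 25 (diester from step 16)
Product: 26 (4Z,1S,3S,6R,7R,8R,10R)-1,10-dihydroxy-3-[(2R)-2-methylbutanoyloxy]germacra-4,11(13)-dien-12,6-olid-8-yl (2S,3S)-2,3-dimethyloxirane-2-carboxylate
Conditions: OsO4 (5 mol %), (DHQ)2PHAL (10 mol %), N-methylmorpholine N-oxide, acetone/H2O, 0 °C
Reagents that add atoms: N-methylmorpholine N-oxide, C[N+]1([O-])CCOCC1; water, O
Why: Osmium tetroxide adds syn to the most electron-rich olefin, C1=C10 (C4=C5 is deactivated by two allylic C–O bonds and the exocyclic olefin is electron-poor), and the dihydroquinine ligand directs attack to the α face of the Sharpless mnemonic (C14 south-west, H1 south-east), which should give the (1S,10R) cis-diol (ligand-accelerated Upjohn dihydroxylation).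

Step 18
Reactants: 26 (cis-diol from step 17)
Product: 27 target, (4Z,1R,3S,6R,7R,8R,10R)-1,10-epoxy-3-[(2R)-2-methylbutanoyloxy]germacra-4,11(13)-dien-12,6-olid-8-yl (2S,3S)-2,3-dimethyloxirane-2-carboxylate
Conditions: PPh3, DIAD (betaine pre-formed), THF, 0 → 40 °C
Reagents that add atoms: none
Why: Mitsunobu cyclodehydration, in which the less hindered secondary C1 hydroxyl is activated as the alkoxyphosphonium ion and displaced by the tertiary C10 hydroxyl with inversion at C1, turning the cis-diol of the Z-olefin into the (1R,10R) trans-epoxide.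

Compound list
1 | methyl angelate, methyl (2Z)-2-methylbut-2-enoate | C/C=C(/C)C(=O)OC | starting material
2 | (2Z)-2-methylbut-2-en-1-ol | C/C=C(/C)CO | intermediate
3 | [(2R,3S)-2,3-dimethyloxiran-2-yl]methanol | OC[C@@]1(C)O[C@H]1C | intermediate
4 | (2S,3S)-2,3-dimethyloxirane-2-carbaldehyde (not isolated) | O=C[C@@]1(C)O[C@H]1C | intermediate
5 | (2S,3S)-2,3-dimethyloxirane-2-carboxylic acid | OC(=O)[C@@]1(C)O[C@H]1C | intermediate
6 | (5S)-5-(hydroxymethyl)furan-2(5H)-one | O=C1O[C@H](CO)C=C1 | starting material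
7 | (5S)-5-{[(tert-butyldiphenylsilyl)oxy]methyl}furan-2(5H)-one | O=C1O[C@H](CO[Si](c2ccccc2)(c2ccccc2)C(C)(C)C)C=C1 | intermediate
8 | (4S,5S)-5-{[(tert-butyldiphenylsilyl)oxy]methyl}-4-(1,3-dioxolan-2-yl)oxolan-2-one | O=C1C[C@H](C2OCCO2)[C@@H](CO[Si](c2ccccc2)(c2ccccc2)C(C)(C)C)O1 | intermediate
9 | (2S,3S)-2-{[(tert-butyldiphenylsilyl)oxy]methyl}-5-oxooxolane-3-carbaldehyde | O=C1C[C@H](C=O)[C@@H](CO[Si](c2ccccc2)(c2ccccc2)C(C)(C)C)O1 | intermediate
10 | O-bis(isopinocampheyl)boryl ether (borinate) of 11 (not isolated) | O=C1C[C@H]([C@H](OB([C@H]2C[C@H]3C[C@@H]([C@@H]2C)C3(C)C)[C@H]2C[C@H]3C[C@@H]([C@@H]2C)C3(C)C)CC(C)=C)[C@@H](CO[Si](c2ccccc2)(c2ccccc2)C(C)(C)C)O1 | intermediate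
11 | (4R,5S)-5-{[(tert-butyldiphenylsilyl)oxy]methyl}-4-[(1R)-1-hydroxy-3-methylbut-3-en-1-yl]oxolan-2-one | O=C1C[C@H]([C@H](O)CC(C)=C)[C@@H](CO[Si](c2ccccc2)(c2ccccc2)C(C)(C)C)O1 | intermediate
12 | mixed anhydride of 5 with 2,4,6-trichlorobenzoic acid (not isolated) | O=C(OC(=O)[C@@]1(C)O[C@H]1C)c1c(Cl)cc(Cl)cc1Cl | intermediate
13 | (1R)-1-[(2S,3R)-2-{[(tert-butyldiphenylsilyl)oxy]methyl}-5-oxooxolan-3-yl]-3-methylbut-3-en-1-yl (2S,3S)-2,3-dimethyloxirane-2-carboxylate | O=C1C[C@H]([C@H](OC(=O)[C@@]2(C)O[C@H]2C)CC(C)=C)[C@@H](CO[Si](c2ccccc2)(c2ccccc2)C(C)(C)C)O1 | intermediate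
14 | (1R)-1-[(2S,3R)-2-(hydroxymethyl)-5-oxooxolan-3-yl]-3-methylbut-3-en-1-yl (2S,3S)-2,3-dimethyloxirane-2-carboxylate | O=C1C[C@H]([C@H](OC(=O)[C@@]2(C)O[C@H]2C)CC(C)=C)[C@@H](CO)O1 | intermediate
15 | (1R)-1-[(2S,3R)-2-formyl-5-oxooxolan-3-yl]-3-methylbut-3-en-1-yl (2S,3S)-2,3-dimethyloxirane-2-carboxylate | O=C1C[C@H]([C@H](OC(=O)[C@@]2(C)O[C@H]2C)CC(C)=C)[C@@H](C=O)O1 | intermediate
16 | (1R)-1-{(2S,3R)-2-[(1Z)-2-iodoprop-1-en-1-yl]-5-oxooxolan-3-yl}-3-methylbut-3-en-1-yl (2S,3S)-2,3-dimethyloxirane-2-carboxylate | O=C1C[C@H]([C@H](OC(=O)[C@@]2(C)O[C@H]2C)CC(C)=C)[C@@H](/C=C(/C)I)O1 | intermediate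
17 | (1R)-3-methyl-1-{(2R,3R)-2-[(1Z)-2-methyl-3-oxoprop-1-en-1-yl]-5-oxooxolan-3-yl}but-3-en-1-yl (2S,3S)-2,3-dimethyloxirane-2-carboxylate | O=C1C[C@H]([C@H](OC(=O)[C@@]2(C)O[C@H]2C)CC(C)=C)[C@@H](/C=C(/C)C=O)O1 | intermediate
18 | O-bis(isopinocampheyl)boryl ether (borinate) of 19 (not isolated) | O=C1C[C@H]([C@H](OC(=O)[C@@]2(C)O[C@H]2C)CC(C)=C)[C@@H](/C=C(/C)[C@@H](OB([C@@H]2C[C@@H]3C[C@H]([C@H]2C)C3(C)C)[C@@H]2C[C@@H]3C[C@H]([C@H]2C)C3(C)C)CC=C)O1 | intermediate
19 | (1R)-1-{(2R,3R)-2-[(1Z,3S)-3-hydroxy-2-methylhexa-1,5-dien-1-yl]-5-oxooxolan-3-yl}-3-methylbut-3-en-1-yl (2S,3S)-2,3-dimethyloxirane-2-carboxylate | O=C1C[C@H]([C@H](OC(=O)[C@@]2(C)O[C@H]2C)CC(C)=C)[C@@H](/C=C(/C)[C@@H](O)CC=C)O1 | intermediate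
20 | (1(10)Z,4Z,3S,6R,7R,8R)-3-hydroxy-13-norgermacra-1(10),4-dien-12,6-olid-8-yl (2S,3S)-2,3-dimethyloxirane-2-carboxylate | O=C1O[C@@H]2/C=C(/C)[C@@H](O)C/C=C(C)\C[C@@H](OC(=O)[C@@]3(C)O[C@H]3C)[C@H]2C1 | intermediate
21 | 11-(dimethylaminomethyl) derivative of 20, C11 epimers (not isolated) | O=C1O[C@@H]2/C=C(/C)[C@@H](O)C/C=C(C)\C[C@@H](OC(=O)[C@@]3(C)O[C@H]3C)[C@H]2C1CN(C)C | intermediate
22 | trimethylammonium iodide from 21 (not isolated) | O=C1O[C@@H]2/C=C(/C)[C@@H](O)C/C=C(C)\C[C@@H](OC(=O)[C@@]3(C)O[C@H]3C)[C@H]2C1C[N+](C)(C)C.[I-] | intermediate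
23 | (1(10)Z,4Z,3S,6R,7R,8R)-3-hydroxygermacra-1(10),4,11(13)-trien-12,6-olid-8-yl (2S,3S)-2,3-dimethyloxirane-2-carboxylate | C=C1C(=O)O[C@@H]2/C=C(/C)[C@@H](O)C/C=C(C)\C[C@@H](OC(=O)[C@@]3(C)O[C@H]3C)[C@@H]12 | intermediate
24 | (R)-2-methylbutanoic acid | CC[C@@H](C)C(=O)O | starting material
25 | (1(10)Z,4Z,3S,6R,7R,8R)-3-[(2R)-2-methylbutanoyloxy]germacra-1(10),4,11(13)-trien-12,6-olid-8-yl (2S,3S)-2,3-dimethyloxirane-2-carboxylate | C=C1C(=O)O[C@@H]2/C=C(/C)[C@@H](OC(=O)[C@H](C)CC)C/C=C(C)\C[C@@H](OC(=O)[C@@]3(C)O[C@H]3C)[C@@H]12 | intermediate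
26 | (4Z,1S,3S,6R,7R,8R,10R)-1,10-dihydroxy-3-[(2R)-2-methylbutanoyloxy]germacra-4,11(13)-dien-12,6-olid-8-yl (2S,3S)-2,3-dimethyloxirane-2-carboxylate | C=C1C(=O)O[C@@H]2/C=C(/C)[C@@H](OC(=O)[C@H](C)CC)C[C@H](O)[C@@](O)(C)C[C@@H](OC(=O)[C@@]3(C)O[C@H]3C)[C@@H]12 | intermediate
27 | (4Z,1R,3S,6R,7R,8R,10R)-1,10-epoxy-3-[(2R)-2-methylbutanoyloxy]germacra-4,11(13)-dien-12,6-olid-8-yl (2S,3S)-2,3-dimethyloxirane-2-carboxylate | C=C1C(=O)O[C@@H]2/C=C(/C)[C@@H](OC(=O)[C@H](C)CC)C[C@H]3O[C@]3(C)C[C@@H](OC(=O)[C@@]3(C)O[C@H]3C)[C@@H]12 | target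

Total step count: 18. Longest linear sequence: 15 steps (steps 4–18, from 6); the epoxy acid 5 (steps 1–3) joins in step 8.

Steps most likely to fail

Step 14 (ring-closing metathesis). The ring may close with E instead of Z geometry at C1=C10 (loss of geometric control); oligomerisation by intermolecular metathesis is the second hazard and is met by dilution. The fallback sets out from 19 and comes back at 27. The (1(10)E,4Z)-cyclodecadiene F1 would be carried through the operations of steps 15 and 16: aminomethylation to the Mannich base F2, quaternisation to the ammonium iodide F3 (neither isolated), elimination to the α-methylene lactone F4 and esterification with 24 to the diester F5. F5 would then be epoxidised directly with mCPBA (NaHCO3, CH2Cl2, 0 °C). Peracid attack on the exposed outer face of the E-olefin, the usual course for germacra-1(10)-enolides, should give the (1R,10R) trans-epoxide 27 in one step, so steps 17 and 18 are not needed.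

Step 17 (dihydroxylation). Osmylation may take the opposite face of C1=C10 (poor facial selectivity in the folded ring), or the exocyclic olefin may be oxidised as well. The fallback sets out from 25 and comes back at 26. Woodward cis-hydroxylation (I2, AgOAc, wet AcOH, rt) places the iodonium ion on the face that osmium prefers and delivers both oxygens to the other face through the 1,3-dioxolan-2-ylium ion, giving the hydroxy acetate F6. Its unhindered secondary acetate would be removed with Candida antarctica lipase B in phosphate buffer/acetone to give 26.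

Step 18 (cyclodehydration). Activation of the hindered secondary C1 hydroxyl may be slow, so that participation by the C3 ester carbonyl or elimination competes with oxirane closure. The fallback sets out from 26 and comes back at 27. Selective sulfonylation of the secondary hydroxyl (MsCl, pyridine, 0 °C) gives the mesylate F7, and DBU in CH2Cl2 closes the oxirane by attack of the tertiary alkoxide with inversion at C1.

Further compounds
F1 | step 14 | (1(10)E,4Z,3S,6R,7R,8R) isomer of 20 | O=C1O[C@@H]2/C=C(/C)[C@@H](O)C/C=C(C)/C[C@@H](OC(=O)[C@@]3(C)O[C@H]3C)[C@H]2C1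
F2 | step 14 | 11-(dimethylaminomethyl) derivative of F1 | O=C1O[C@@H]2/C=C(/C)[C@@H](O)C/C=C(C)/C[C@@H](OC(=O)[C@@]3(C)O[C@H]3C)[C@H]2C1CN(C)C
F3 | step 14 | trimethylammonium iodide from F2 | O=C1O[C@@H]2/C=C(/C)[C@@H](O)C/C=C(C)/C[C@@H](OC(=O)[C@@]3(C)O[C@H]3C)[C@H]2C1C[N+](C)(C)C.[I-]
F4 | step 14 | (1(10)E) isomer of 23 | C=C1C(=O)O[C@@H]2/C=C(/C)[C@@H](O)C/C=C(C)/C[C@@H](OC(=O)[C@@]3(C)O[C@H]3C)[C@@H]12
F5 | step 14 | (1(10)E) isomer of 25 | C=C1C(=O)O[C@@H]2/C=C(/C)[C@@H](OC(=O)[C@H](C)CC)C/C=C(C)/C[C@@H](OC(=O)[C@@]3(C)O[C@H]3C)[C@@H]12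
F6 | step 17 | 1-O-acetate of 26 | C=C1C(=O)O[C@@H]2/C=C(/C)[C@@H](OC(=O)[C@H](C)CC)C[C@H](OC(C)=O)[C@@](O)(C)C[C@@H](OC(=O)[C@@]3(C)O[C@H]3C)[C@@H]12
F7 | step 18 | 1-O-methanesulfonate of 26 | C=C1C(=O)O[C@@H]2/C=C(/C)[C@@H](OC(=O)[C@H](C)CC)C[C@H](OS(C)(=O)=O)[C@@](O)(C)C[C@@H](OC(=O)[C@@]3(C)O[C@H]3C)[C@@H]12
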